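**Plan**
- Retrosynthesis: the interflavan C4–C8 bond is cut first (upper unit as a ring A para-quinone methide, lower unit as a C8 aryl-metal). Each flavan unit is then cut at C3–OH (hydroboration of a flav-2-ene) and finally, in ring C, at O1–C8a and C3–C4.
- Enabling feature: O1 sits on aromatic C8a, ortho to C4a, which carries benzylic C4. A 2-bromobenzyl bromide is thus a 1,3-dielectrophile (C4, C8a), and an aryl methyl ketone enolate the matching 1,3-dinucleophile (C3, O1).
- Forward: one annulation closes ring C as the achiral 4H-chromene 6, which supplies both halves of the dimer. The two rings C are then elaborated separately and joined C4→C8.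
- Stereochemistry: enantiomeric IpcBH2 reagents set (2R,3S) in the lower unit and (2S,3R) in the upper unit. C3 of the upper unit is inverted through the ketone with LiBH(s-Bu)3 to give 2,3-cis. C4 is set by aryl addition anti to the 3-benzyloxy group.
- Regiochemistry of the 4→8 link: metalation of C8 between O1 and the 7-methoxymethoxy group. C4 of the upper unit is oxygenated with DDQ/MeOH while the 7-oxygen is still masked; the freed 7-OH, para to C4a, releases the ring A quinone methide only in the coupling flask.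

Key step: step 3

Assumption: the facial sense of IpcBH2 on chromene 6 is taken to follow that known for 1-arylcycloalkenes (reagent from (+)-α-pinene gives the (S)-carbinol); if it proves opposite, the two antipodal reagents are exchanged between steps 4 and 5.

**Step 1**
Reactants: 1 3-bromo-4-methylphenol
Product: 2 2-bromo-4-(methoxymethoxy)-1-methylbenzene
Conditions: MOMCl, i-Pr2NEt, CH2Cl2, 0 °C → rt
Reagents that add atoms: chloromethyl methyl ether, COCCl
Why: Williamson-type O-alkylation of the phenol with a reactive α-chloro ether installs an acetal that later directs metalation and is cleaved by mild acid.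

**Step 2**
Reactants: 2 2-bromo-4-(methoxymethoxy)-1-methylbenzene
Product: 3 2-bromo-1-(bromomethyl)-4-(methoxymethoxy)benzene
Conditions: NBS, AIBN (cat.), PhCF3, 80 °C
Reagents that add atoms: N-bromosuccinimide, O=C1CCC(=O)N1Br
Why: Wohl–Ziegler radical bromination should occur at the only benzylic methyl group, the non-polar radical conditions disfavouring ring bromination.

**Step 3**
Reactants: 3 2-bromo-1-(bromomethyl)-4-(methoxymethoxy)benzene; 4 1-[3,4-bis(benzyloxy)phenyl]ethan-1-one
Product: 6 2-[3,4-bis(benzyloxy)phenyl]-7-(methoxymethoxy)-4H-chromene, via ketone 5 (not isolated)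
Conditions: 4 (1.5 equiv), LiN(SiMe3)2, THF, −78 °C; add 3, −78 → 0 °C; then NaOt-Bu, CuI (10 mol %), 1,10-phenanthroline (20 mol %), THF exchanged for toluene, 100 °C, same flask
Reagents that add atoms: none
Why: The lithium enolate of 4 is C-benzylated by 3 in an SN2 displacement (C3–C4), and the resulting ketone 5, re-enolised by NaOt-Bu, closes ring C through its enolate oxygen by an Ullmann-type coupling at the ortho C–Br bond (oxidative addition to monovalent copper, C–O reductive elimination from trivalent copper), forming O1–C8a. The closest known reaction type is the one-pot C-benzylation/copper-catalysed intramolecular enolate O-arylation that converts 2-bromobenzyl bromides and enolisable carbonyl compounds into 4H-chromenes. Ring C closes in a formal 6-exo-trig mode, the enolate oxygen attacking aromatic C8a while bromide leaves outside the new ring. No stereocentre is created: the product is a planar, achiral enol ether, whose two enantiotopic faces are then addressed by reagent control in steps 4 and 5. The step needs C- over O-benzylation and mono- over dialkylation, secured by the lithium counter-ion in THF, the excess of enolate and the low temperature, and O- over C-arylation, secured by geometry because C-arylation would require a four-membered ring. The methoxymethyl and benzyl ethers should be inert to both stages.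

**Step 4**
Reactants: 6 2-[3,4-bis(benzyloxy)phenyl]-7-(methoxymethoxy)-4H-chromene
Product: 7 (2R,3S)-2-[3,4-bis(benzyloxy)phenyl]-7-(methoxymethoxy)-3,4-dihydro-2H-chromen-3-ol (2,3-trans)
Conditions: IpcBH2 derived from (+)-α-pinene, THF, −25 °C; then NaOH, H2O2, 0 °C → rt
Reagents that add atoms: hydrogen peroxide, OO
Why: Asymmetric hydroboration–oxidation of the trisubstituted aryl enol ether places boron on C3 (β to O1 and to the aryl group); syn addition fixes 2,3-trans, and the chiral borane selects the face that gives (3S), hence (2R,3S), with oxidation proceeding with retention.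

**Step 5**
Reactants: 6 2-[3,4-bis(benzyloxy)phenyl]-7-(methoxymethoxy)-4H-chromene
Product: 8 (2S,3R)-2-[3,4-bis(benzyloxy)phenyl]-7-(methoxymethoxy)-3,4-dihydro-2H-chromen-3-ol (2,3-trans)
Conditions: IpcBH2 derived from (−)-α-pinene, THF, −25 °C; then NaOH, H2O2, 0 °C → rt
Reagents that add atoms: hydrogen peroxide, OO
Why: The same asymmetric hydroboration–oxidation with the antipodal reagent should deliver the mirror-image trans alcohol, which fixes C2 of the upper unit as (S).

**Step 6**
Reactants: 8 (2S,3R)-2-[3,4-bis(benzyloxy)phenyl]-7-(methoxymethoxy)-3,4-dihydro-2H-chromen-3-ol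
Product: 9 (2S)-2-[3,4-bis(benzyloxy)phenyl]-7-(methoxymethoxy)-2H-chromen-3(4H)-one
Conditions: Dess–Martin periodinane, CH2Cl2, rt
Reagents that add atoms: none
Why: Dess–Martin oxidation is neutral and fast, so the ketone should form without enolisation of the adjacent C2 stereocentre, as is usual for protected flavan-3-ols.

**Step 7**
Reactants: 9 (2S)-2-[3,4-bis(benzyloxy)phenyl]-7-(methoxymethoxy)-2H-chromen-3(4H)-one
Product: 10 (2S,3S)-2-[3,4-bis(benzyloxy)phenyl]-7-(methoxymethoxy)-3,4-dihydro-2H-chromen-3-ol (2,3-cis)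
Conditions: LiBH(s-Bu)3, THF, −78 °C; then H2O
Reagents that add atoms: none
Why: Diastereoselective reduction by a bulky trialkylborohydride delivers hydride to the face that leaves the 3-hydroxyl axial and cis to the equatorial 2-aryl group, the established way from 2,3-trans to 2,3-cis flavan-3-ols.

**Step 8**
Reactants: 10 (2S,3S)-2-[3,4-bis(benzyloxy)phenyl]-7-(methoxymethoxy)-3,4-dihydro-2H-chromen-3-ol
Product: 11 (2S,3S)-3-(benzyloxy)-2-[3,4-bis(benzyloxy)phenyl]-7-(methoxymethoxy)-3,4-dihydro-2H-chromene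
Conditions: NaH, BnBr, n-Bu4NI (cat.), DMF, 0 °C → rt
Reagents that add atoms: benzyl bromide, BrCc1ccccc1
Why: Williamson etherification masks the 3-hydroxyl as a non-acidic, weakly coordinating ether that later shields one face of C4; no stereocentre is touched.

**Step 9**
Reactants: 11 (2S,3S)-3-(benzyloxy)-2-[3,4-bis(benzyloxy)phenyl]-7-(methoxymethoxy)-3,4-dihydro-2H-chromene
Product: 12 (2S,3S,4R)-3-(benzyloxy)-2-[3,4-bis(benzyloxy)phenyl]-4-methoxy-7-(methoxymethoxy)-3,4-dihydro-2H-chromene
Conditions: DDQ (1.5 equiv), CH2Cl2/MeOH (4:1), 0 °C → rt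
Reagents that add atoms: methanol, CO
Why: DDQ-mediated benzylic C–H oxidation, the established C4 oxygenation of O-protected flavan-3-ols, abstracts hydride from C4 (para to the 7-methoxymethoxy group and ortho to O1) and methanol captures the stabilised benzylic cation anti to the 3-benzyloxy group to give the 3,4-trans (4R) methyl ether, the masked 7-oxygen ruling out a quinone methide at this stage.

**Step 10**
Reactants: 12 (2S,3S,4R)-3-(benzyloxy)-2-[3,4-bis(benzyloxy)phenyl]-4-methoxy-7-(methoxymethoxy)-3,4-dihydro-2H-chromene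
Product: 13 (2S,3S,4R)-3-(benzyloxy)-2-[3,4-bis(benzyloxy)phenyl]-4-methoxy-3,4-dihydro-2H-chromen-7-ol
Conditions: HCl (cat.), MeOH/THF, 45 °C
Reagents that add atoms: none
Why: Acid-catalysed acetal exchange with methanol removes the aryl methoxymethyl group while benzyl ethers are stable to dilute acid, and any ionisation of the benzylic 4-methoxy group in methanol only returns the same ether, possible epimerisation at C4 being without consequence because C4 becomes trigonal in step 11.

**Step 11**
Reactants: 7 (2R,3S)-2-[3,4-bis(benzyloxy)phenyl]-7-(methoxymethoxy)-3,4-dihydro-2H-chromen-3-ol; 13 (2S,3S,4R)-3-(benzyloxy)-2-[3,4-bis(benzyloxy)phenyl]-4-methoxy-3,4-dihydro-2H-chromen-7-ol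
Product: 17 (2S,3S,4S)-3-(benzyloxy)-2-[3,4-bis(benzyloxy)phenyl]-4-[(2R,3S)-2-[3,4-bis(benzyloxy)phenyl]-3-hydroxy-7-(methoxymethoxy)-3,4-dihydro-2H-chromen-8-yl]-3,4-dihydro-2H-chromen-7-ol, via aryllithium 14 (not isolated), via arylmagnesium bromide 15 (not isolated), via quinone methide 16 (not isolated)
Conditions: 7 (2.5 equiv), n-BuLi (5.2 equiv), THF, −20 → 0 °C; MgBr2·OEt2, 0 °C; then 13 (1 equiv), THF/toluene, 0 °C → rt; aqueous work-up (excess 7 recovered)
Reagents that add atoms: none
Why: Directed ortho-metalation places the metal at C8 between O1 and the methoxymethoxy group (14); after transmetalation one equivalent of 15 deprotonates the phenol of 13, magnesium-assisted loss of methoxide releases the ring A para-quinone methide 16, and 1,6-addition of 15 to C4 anti to the axial 3-benzyloxy group should give the 4→8 bond with 3,4-trans (4S) configuration.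

**Step 12**
Reactants: 17 (2S,3S,4S)-3-(benzyloxy)-2-[3,4-bis(benzyloxy)phenyl]-4-[(2R,3S)-2-[3,4-bis(benzyloxy)phenyl]-3-hydroxy-7-(methoxymethoxy)-3,4-dihydro-2H-chromen-8-yl]-3,4-dihydro-2H-chromen-7-ol
Product: 18 (2S,3S,4S)-2-(3,4-dihydroxyphenyl)-4-[(2R,3S)-2-(3,4-dihydroxyphenyl)-3,7-dihydroxy-3,4-dihydro-2H-chromen-8-yl]-3,4-dihydro-2H-chromene-3,7-diol
Conditions: H2 (1 atm), Pd(OH)2/C, THF/MeOH, rt; then HCl (0.2 M), 40 °C, same pot
Reagents that add atoms: none
Why: Hydrogenolysis cleaves the five benzyl ethers and acid-catalysed acetal exchange removes the remaining methoxymethyl group, conditions under which the 5-deoxy interflavan bond and all five stereocentres should be stable.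

**Compound list**
1 | 3-bromo-4-methylphenol | Cc1ccc(O)cc1Br | starting material
2 | 2-bromo-4-(methoxymethoxy)-1-methylbenzene | COCOc1ccc(C)c(Br)c1 | intermediate
3 | 2-bromo-1-(bromomethyl)-4-(methoxymethoxy)benzene | COCOc1ccc(CBr)c(Br)c1 | intermediate
4 | 1-[3,4-bis(benzyloxy)phenyl]ethan-1-one | CC(=O)c1ccc(OCc2ccccc2)c(OCc2ccccc2)c1 | starting material
5 | 1-[3,4-bis(benzyloxy)phenyl]-3-[2-bromo-4-(methoxymethoxy)phenyl]propan-1-one | COCOc1ccc(CCC(=O)c2ccc(OCc3ccccc3)c(OCc3ccccc3)c2)c(Br)c1 | intermediate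
6 | 2-[3,4-bis(benzyloxy)phenyl]-7-(methoxymethoxy)-4H-chromene | COCOc1ccc2c(c1)OC(c1ccc(OCc3ccccc3)c(OCc3ccccc3)c1)=CC2 | intermediate
7 | (2R,3S)-2-[3,4-bis(benzyloxy)phenyl]-7-(methoxymethoxy)-3,4-dihydro-2H-chromen-3-ol | COCOc1ccc2c(c1)O[C@H](c1ccc(OCc3ccccc3)c(OCc3ccccc3)c1)[C@@H](O)C2 | intermediate
8 | (2S,3R)-2-[3,4-bis(benzyloxy)phenyl]-7-(methoxymethoxy)-3,4-dihydro-2H-chromen-3-ol | COCOc1ccc2c(c1)O[C@@H](c1ccc(OCc3ccccc3)c(OCc3ccccc3)c1)[C@H](O)C2 | intermediate
9 | (2S)-2-[3,4-bis(benzyloxy)phenyl]-7-(methoxymethoxy)-2H-chromen-3(4H)-one | COCOc1ccc2c(c1)O[C@@H](c1ccc(OCc3ccccc3)c(OCc3ccccc3)c1)C(=O)C2 | intermediate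
10 | (2S,3S)-2-[3,4-bis(benzyloxy)phenyl]-7-(methoxymethoxy)-3,4-dihydro-2H-chromen-3-ol | COCOc1ccc2c(c1)O[C@@H](c1ccc(OCc3ccccc3)c(OCc3ccccc3)c1)[C@@H](O)C2 | intermediate
11 | (2S,3S)-3-(benzyloxy)-2-[3,4-bis(benzyloxy)phenyl]-7-(methoxymethoxy)-3,4-dihydro-2H-chromene | COCOc1ccc2c(c1)O[C@@H](c1ccc(OCc3ccccc3)c(OCc3ccccc3)c1)[C@@H](OCc1ccccc1)C2 | intermediate
12 | (2S,3S,4R)-3-(benzyloxy)-2-[3,4-bis(benzyloxy)phenyl]-4-methoxy-7-(methoxymethoxy)-3,4-dihydro-2H-chromene | COCOc1ccc2c(c1)O[C@@H](c1ccc(OCc3ccccc3)c(OCc3ccccc3)c1)[C@@H](OCc1ccccc1)[C@@H]2OC | intermediate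
13 | (2S,3S,4R)-3-(benzyloxy)-2-[3,4-bis(benzyloxy)phenyl]-4-methoxy-3,4-dihydro-2H-chromen-7-ol | Oc1ccc2c(c1)O[C@@H](c1ccc(OCc3ccccc3)c(OCc3ccccc3)c1)[C@@H](OCc1ccccc1)[C@@H]2OC | intermediate
14 | C8-lithiated lithium alkoxide of 7 | COCOc1ccc2c(c1[Li])O[C@H](c1ccc(OCc3ccccc3)c(OCc3ccccc3)c1)[C@@H](O[Li])C2 | intermediate
15 | C8-bromomagnesio derivative of the alkoxide of 7 | COCOc1ccc2c(c1[Mg]Br)O[C@H](c1ccc(OCc3ccccc3)c(OCc3ccccc3)c1)[C@@H](O[Li])C2 | intermediate
16 | (2S,3S)-3-(benzyloxy)-2-[3,4-bis(benzyloxy)phenyl]-2,3-dihydro-7H-chromen-7-one (ring A para-quinone methide) | O=C1C=CC2=C[C@H](OCc3ccccc3)[C@H](c3ccc(OCc4ccccc4)c(OCc4ccccc4)c3)OC2=C1 | intermediate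
17 | (2S,3S,4S)-3-(benzyloxy)-2-[3,4-bis(benzyloxy)phenyl]-4-[(2R,3S)-2-[3,4-bis(benzyloxy)phenyl]-3-hydroxy-7-(methoxymethoxy)-3,4-dihydro-2H-chromen-8-yl]-3,4-dihydro-2H-chromen-7-ol | Oc1ccc2c(c1)O[C@@H](c1ccc(OCc3ccccc3)c(OCc3ccccc3)c1)[C@@H](OCc1ccccc1)[C@@H]2c1c(OCOC)ccc2c1O[C@H](c1ccc(OCc3ccccc3)c(OCc3ccccc3)c1)[C@@H](O)C2 | intermediate
18 | (2S,3S,4S)-2-(3,4-dihydroxyphenyl)-4-[(2R,3S)-2-(3,4-dihydroxyphenyl)-3,7-dihydroxy-3,4-dihydro-2H-chromen-8-yl]-3,4-dihydro-2H-chromene-3,7-diol | Oc1ccc2c(c1)O[C@@H](c1ccc(O)c(O)c1)[C@@H](O)[C@@H]2c1c(O)ccc2c1O[C@H](c1ccc(O)c(O)c1)[C@@H](O)C2 | target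

**Step count**
Total: 12 steps. Longest linear sequence: 11 steps (1, 2, 3, 5, 6, 7, 8, 9, 10, 11, 12); step 4 is the short branch to the lower unit.

**Steps most likely to fail, with fallbacks**

Step 11. The quinone methide may tautomerise to the 3-benzyloxy-flav-3-ene before it is captured, the hindered aryl-magnesium species may act only as a base, or facial control at C4 may erode. The fallback replaces the organometallic addition by an acid-mediated Friedel–Crafts coupling whose regiochemistry is enforced by a blocking bromine. It sets out from 7 and 13 and comes back to the route at 18. Bromination of 7 with N-bromosuccinimide in CH2Cl2 at low temperature should occur at C6, para to O1, to give (2R,3S)-6-bromo-2-[3,4-bis(benzyloxy)phenyl]-7-(methoxymethoxy)-3,4-dihydro-2H-chromen-3-ol F1. Acetylation of 13 (Ac2O, pyridine) gives the 7-acetate F2, which lowers the nucleophilicity of its own ring A. Ionisation of the 4-methoxy group of F2 with catalytic Me3SiOTf in CH2Cl2 at −78 °C in the presence of excess F1 should give the 4→8 linked, 3,4-trans bromo acetate dimer F3. Hydrogenolysis over Pd(OH)2/C with Et3N (benzyl and C–Br cleavage), then HCl in methanol (methoxymethyl and acetyl cleavage), gives 18.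

Step 3. The enolate may be benzylated twice, or oxidative addition of the electron-rich aryl bromide to copper may be too slow for ring C to close. The fallback builds ring C with the phenol oxygen in place from the start. It sets out from commercial 7-hydroxycoumarin and comes back at 6. Methoxymethylation gives 7-(methoxymethoxy)-2H-chromen-2-one F4. Hydrogenation of the C3=C4 bond over Pd/C gives 7-(methoxymethoxy)chroman-2-one F5. Addition of 3,4-bis(benzyloxy)phenyllithium (from commercial 4-bromo-1,2-bis(benzyloxy)benzene and n-BuLi) at −78 °C gives the lactol 2-[3,4-bis(benzyloxy)phenyl]-7-(methoxymethoxy)chroman-2-ol F6. Dehydration with MsCl and Et3N gives 6.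

Step 4 (and its mirror image, step 5). Enantioselectivity of the hydroboration of this enol ether may be insufficient. The fallback replaces reagent control by resolution and uses both enantiomers. It sets out from 6 and comes back at 7 and 8. Hydroboration with BH3·THF and oxidation gives the racemic trans alcohol F7 (equimolar 7 and 8). Acylation with vinyl acetate and Burkholderia cepacia lipase should, by the empirical rule for secondary alcohols, convert the (3R) enantiomer into (2S,3R)-2-[3,4-bis(benzyloxy)phenyl]-7-(methoxymethoxy)-3,4-dihydro-2H-chromen-3-yl acetate F8 and leave 7. After separation, K2CO3 in methanol converts F8 into 8.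

**Further compounds**
F1 | step 11 | (2R,3S)-6-bromo-2-[3,4-bis(benzyloxy)phenyl]-7-(methoxymethoxy)-3,4-dihydro-2H-chromen-3-ol | COCOc1c(Br)cc2c(c1)O[C@H](c1ccc(OCc3ccccc3)c(OCc3ccccc3)c1)[C@@H](O)C2
F2 | step 11 | (2S,3S,4R)-3-(benzyloxy)-2-[3,4-bis(benzyloxy)phenyl]-4-methoxy-3,4-dihydro-2H-chromen-7-yl acetate | CC(=O)Oc1ccc2c(c1)O[C@@H](c1ccc(OCc3ccccc3)c(OCc3ccccc3)c1)[C@@H](OCc1ccccc1)[C@@H]2OC
F3 | step 11 | 6-bromo (lower unit), 7-O-acetyl (upper unit) analogue of 17 | CC(=O)Oc1ccc2c(c1)O[C@@H](c1ccc(OCc3ccccc3)c(OCc3ccccc3)c1)[C@@H](OCc1ccccc1)[C@@H]2c1c(OCOC)c(Br)cc2c1O[C@H](c1ccc(OCc3ccccc3)c(OCc3ccccc3)c1)[C@@H](O)C2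
F4 | step 3 | 7-(methoxymethoxy)-2H-chromen-2-one | COCOc1ccc2ccc(=O)oc2c1
F5 | step 3 | 7-(methoxymethoxy)chroman-2-one | COCOc1ccc2CCC(=O)Oc2c1
F6 | step 3 | 2-[3,4-bis(benzyloxy)phenyl]-7-(methoxymethoxy)chroman-2-ol (lactol, both anomers) | COCOc1ccc2CCC(O)(c3ccc(OCc4ccccc4)c(OCc4ccccc4)c3)Oc2c1
F7 | step 4 | racemic trans-2-[3,4-bis(benzyloxy)phenyl]-7-(methoxymethoxy)-3,4-dihydro-2H-chromen-3-ol (7 plus 8) | COCOc1ccc2c(c1)O[C@H](c1ccc(OCc3ccccc3)c(OCc3ccccc3)c1)[C@@H](O)C2.COCOc1ccc2c(c1)O[C@@H](c1ccc(OCc3ccccc3)c(OCc3ccccc3)c1)[C@H](O)C2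
F8 | step 4 | (2S,3R)-2-[3,4-bis(benzyloxy)phenyl]-7-(methoxymethoxy)-3,4-dihydro-2H-chromen-3-yl acetate | COCOc1ccc2c(c1)O[C@@H](c1ccc(OCc3ccccc3)c(OCc3ccccc3)c1)[C@H](OC(C)=O)C2
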